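Percent of the substrate charged is the unit we read in: each reading is an amount formed by its time, not a rate.

| flask | substrate | first nucleophile | second nucleophile | remark | time |
|---|---|---|---|---|---|
| maple | 0.25 M | 0.50 M | 1 M | run made earlier |  |
| ash | 0.12 M | 0.50 M | 1 M | run made earlier |  |
| cedar | 0.19 M | 0.50 M | 1 M | run made earlier |  |
| alder | 0.25 M | 0.50 M | 1.5 M | run made earlier |  |
| winter | 0.25 M (fed, over 1.5 h) | 0.500 M | 1.00 M | all else is in the flask from the start; the feed brings no volume worth counting | 2.0 h |
| midnight | 0.25 M | 0.500 M | 1.00 M | everything together at the start | 2.0 h |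
| dusk | 0.25 M | 0.500 M (fed, over 1.5 h) | 1.00 M | all else is in the flask from the start; the feed brings no volume worth counting | 2.0 h |

| run | time / min | target / % | other capture product / % |
|---|---|---|---|
| maple | 20.0 | 1.3 | 10.2 |
| maple | 40.0 | 3.2 | 17.9 |
| maple | 60.0 | 3.4 | 23.7 |
| maple | 80.0 | 4.0 | 26.2 |
| maple | 90.0 | 6.7 | 28.2 |
| maple | 120 | 8.3 | 30.7 |
| ash | 12.0 | 0 | 6.4 |
| ash | 25.0 | 1.5 | 13.9 |
| ash | 40.0 | 3.9 | 17.1 |
| ash | 50.0 | 1.9 | 23.1 |
| ash | 60.0 | 6.3 | 23.9 |
| ash | 80.0 | 4.5 | 29.6 |
| cedar | 5.00 | 0.7 | 5.0 |
| cedar | 15.0 | 1.6 | 9.2 |
| cedar | 25.0 | 2.5 | 13.0 |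
| cedar | 40.0 | 2.9 | 18.7 |
| cedar | 60.0 | 4.9 | 23.5 |
| cedar | 80.0 | 5.5 | 28.2 |
| alder | 15.0 | 1.4 | 10.5 |
| alder | 30.0 | 1.6 | 19.6 |
| alder | 40.0 | 2.3 | 22.3 |
| alder | 60.0 | 1.5 | 28.4 |
| alder | 80.0 | 4.2 | 32.9 |

(each reading ± 1 percentage point)



- the flask with the highest share of target in target plus other capture product ("all alike" if they lie within 1.5 percentage points) (winter / midnight / dusk / all alike)
- share of target in target plus other capture product at the end, winter
- share of target in target plus other capture product at the end, midnight
- share of target in target plus other capture product at the end, dusk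

Maple has the charges of midnight. Its other capture product slows 4.53-fold between the first 20.0 min and the stretch after 80.0 min. Yet target gains 4.0 % in the first 80.0 min and 4.3 percentage points in the next 40.0 min, so supply holds up while the competitor fades. Capture has used 0.0767 M of 1 M of second nucleophile, far less than the charge, so we take a separate first-order loss, with a reading of 0.0168 min⁻¹, a half-time of 41.3 min.

Two limits are easy. With second nucleophile held at its charge, the odds of target over other capture product (a selectivity factor) stay at their starting value, and feeding substrate changes nothing. With it gone at once, the share is 100 percent. Between them stands the exposure, the mean fraction of its charge that second nucleophile shows to the substrate present. We assume odds proportional to first nucleophile over exposure, with substrate steady once in.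

Midnight has exposure 0.430. Maple's end odds, 0.270, give 0.116 at full charge and a midnight share of 21.3 %. Winter's substrate arrives late, so its exposure is 0.304, and its share is 27.7 %. Dusk keeps midnight's exposure, but its first nucleophile averages 62.5 % of charge, giving 14.5 %. We commit to winter as highest.

The forecast chose midnight, with 15.5 %, 16 % and 10 % for winter, midnight and dusk, holding that “Feeding substrate leaves the nucleophile ratio unchanged”.

The flasks give winter first, with 31.9 % for winter, 22.8 % for midnight and 16.3 % for dusk.

    second nucleophile + intermediate → other capture product (k = 4.00 L mol⁻¹ min⁻¹)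
    substrate ⇌ intermediate (K = 0.00600, k = 0.00950 min⁻¹)
    first nucleophile + intermediate → target (k = 0.710 L mol⁻¹ min⁻¹)
    intermediate → side product (k = 0.0280 min⁻¹)
    second nucleophile → decomposed reagent (k = 0.0220 min⁻¹)

In winter, second nucleophile has a half-life of 0.53 h by decomposition, shorter than the feed of 1.5 h. At 2.00 h that step uses it 6.7 times as fast as capture does. Exposure 0.304 gave winter odds of 0.383, and the flask ends at 0.468. For winter with 2.0 M of first nucleophile, the same exposure gives odds of 1.53, a share of 60.5 %. The computed flask gives 63.7 %.

(The earlier runs and the new flask were computed with made-up constants, and the scatter is random.)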